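**Plan** (ring locants: C1 = tertiary carbinol bearing C7H2OBz, C2 = C=O, C3 = CH2, C4 = CHOH, C5 = CHOBz, C6 = CHOH)
Enabling feature: on the single six-membered ring, O5 (benzoate) and O6 (hydroxyl) are trans, which marks an epoxide opened at C5. The parent C5=C6 alkene lies between C4 and C1, and each of these can carry a vinyl group in an open chain.
Cuts, in retrosynthetic order: O4–Si; C5–OBz and the C5/C6 epoxide oxygen; C5=C6 (ring-closing metathesis); C3–C4 (aldol); C7–OBz and the C1/C7 epoxide oxygen; the C1–C6 vinyl unit (enyne metathesis).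
Forward order: a four-carbon alkynol and ethylene give the C7–C1(C6=)–C2–C3 block, a C3 enal adds C4–C5=, metathesis closes the only ring, and O6 and O5 go onto the ring last.
Stereochemistry: C1 comes from a matched Katsuki–Sharpless epoxidation (L-(+)-DIPT reinforced by an (S)-carbinol that later becomes the C2 ketone). C4 comes from the Ipc ligands of a boron aldol, C6 from O1-directed epoxidation, and C5 from SN2 inversion by benzoate.

Key step: step 8

Assumption: (S)-but-3-yn-2-ol is taken as the commercial enantiopure alcohol, and the C1–C7 locants defined above are used for every intermediate.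

Step 1
Reactants: 1 (S)-but-3-yn-2-ol; 2 ethylene
Product: 3 (2S)-3-methylidenepent-4-en-2-ol
Conditions: 2 (4 atm), (H2IMes)(PCy3)Cl2Ru=CHPh (second-generation Grubbs catalyst, 5 mol %), CH2Cl2, rt
Reagents that add atoms: none
Why: Cross enyne metathesis of a terminal alkyne with ethylene turns the C≡CH unit into a 2-substituted buta-1,3-diene; this catalyst tolerates free secondary propargylic alcohols, and the carbinol centre is not touched, so its (S) configuration is carried over.

Step 2
Reactants: 3 (2S)-3-methylidenepent-4-en-2-ol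
Product: 4 (1S)-1-[(2R)-2-ethenyloxiran-2-yl]ethan-1-ol
Conditions: Ti(OiPr)4 (15 mol %), L-(+)-DIPT (18 mol %), tBuOOH (2 equiv, decane), 4 Å MS, CH2Cl2, −20 °C; non-basic work-up (citric acid, Et2O–acetone)
Reagents that add atoms: tert-butyl hydroperoxide, CC(C)(C)OO
Why: The Katsuki–Sharpless epoxidation acts only on the allylic 1,1-disubstituted alkene, and L-(+)-tartrate and the (S)-carbinol (which avoids A1,2 strain with the vinyl group) select the same alkene face, so this matched pair should set the quaternary centre (future C1) as (R) in the erythro epoxy alcohol.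

Step 3
Reactants: 4 (1S)-1-[(2R)-2-ethenyloxiran-2-yl]ethan-1-ol; 5 benzoic acid
Product: 6 (2R,3S)-2-ethenyl-2,3-dihydroxybutyl benzoate
Conditions: PhCO2H (1.5 equiv), Ti(OiPr)4 (1.5 equiv), CH2Cl2, 0 °C → rt; aq. tartaric acid
Reagents that add atoms: none
Why: Titanium-alkoxide-assisted opening of a 2,3-epoxy alcohol (Caron–Sharpless conditions) sends the carboxylate by SN2 to the carbon remote from the carbinol, here the unhindered CH2 (C7), so the C1–O bond keeps its configuration and no base is present to start a Payne rearrangement.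

Step 4
Reactants: 6 (2R,3S)-2-ethenyl-2,3-dihydroxybutyl benzoate
Product: 7 (2R)-2-ethenyl-2-hydroxy-3-oxobutyl benzoate
Conditions: IBX (1.5 equiv), DMSO, rt
Reagents that add atoms: none
Why: IBX oxidation converts the secondary alcohol of a secondary/tertiary 1,2-diol into the alpha-hydroxy ketone without glycol cleavage, which erases the auxiliary carbinol centre and leaves C1 configurationally safe because it bears no hydrogen.

Step 5
Reactants: 7 (2R)-2-ethenyl-2-hydroxy-3-oxobutyl benzoate
Product: 8 (2R)-2-ethenyl-3-oxo-2-(trimethylsilyloxy)butyl benzoate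
Conditions: 1-(trimethylsilyl)imidazole, CH2Cl2, rt
Reagents that add atoms: 1-(trimethylsilyl)imidazole, C[Si](C)(C)n1ccnc1
Why: O-silylation with this strong but nearly neutral silyl donor caps the tertiary hydroxyl, which would otherwise consume the chloroborane of the next step, without forming the silyl enol ether of the methyl ketone or moving the benzoate.

Step 6
Reactants: 8 (2R)-2-ethenyl-3-oxo-2-(trimethylsilyloxy)butyl benzoate; 9 acrolein
Product: 12 (3R,6R)-3-(benzoyloxymethyl)-6-hydroxy-3-(trimethylsilyloxy)octa-1,7-dien-4-one, via enol borinate 10 (not isolated), via boron aldolate 11 (not isolated)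
Conditions: (−)-Ipc2BCl (1.5 equiv), Et3N (2 equiv), Et2O, 0 °C; 9 (3 equiv), −78 → −20 °C; 30% H2O2, MeOH, pH 7 buffer, 0 °C
Reagents that add atoms: none
Why: In this boron aldol reaction of a methyl ketone only the CH3 side can enolize, the enol diisopinocampheylborinate adds 1,2 to the enal, and the Ipc ligands made from (+)-alpha-pinene steer it to the Re face of acrolein to give (R)-C4; induction with methyl ketones is only moderate, but the minor C4 epimer is a diastereomer and should be removable by chromatography.

Step 7
Reactants: 12 (3R,6R)-3-(benzoyloxymethyl)-6-hydroxy-3-(trimethylsilyloxy)octa-1,7-dien-4-one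
Product: 14 (3R,6R)-3-(benzoyloxymethyl)-6-(tert-butyldimethylsilyloxy)-3-hydroxyocta-1,7-dien-4-one, via bis-silyl ether 13 (not isolated)
Conditions: TBSOTf (1.3 equiv), 2,6-lutidine (2 equiv), CH2Cl2, −78 °C; then citric acid, MeOH, 0 °C → rt
Reagents that add atoms: tert-butyldimethylsilyl trifluoromethanesulfonate, CC(C)(C)[Si](C)(C)OS(=O)(=O)C(F)(F)F
Why: Low-temperature silylation of the aldol adduct avoids retro-aldol and elimination, and the mild acid methanolysis that follows removes a trimethylsilyl ether far faster than a secondary tert-butyldimethylsilyl ether, so O1 is freed as a later directing group while O4 stays masked.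

Step 8
Reactants: 14 (3R,6R)-3-(benzoyloxymethyl)-6-(tert-butyldimethylsilyloxy)-3-hydroxyocta-1,7-dien-4-one
Product: 15 [(1R,4R)-4-(tert-butyldimethylsilyloxy)-1-hydroxy-6-oxocyclohex-2-en-1-yl]methyl benzoate
Conditions: (H2IMes)(PCy3)Cl2Ru=CHPh (second-generation Grubbs catalyst, 5 mol %), CH2Cl2 (5 mM), 40 °C
Reagents that add atoms: none
Why: The ruthenium benzylidene first exchanges with the vinyl group on the secondary carbon C4 to place the carbene on C5; this carbene adds [2+2] to the vinyl group on C1, and cycloreversion of the ruthenacyclobutane releases the ring and a ruthenium methylidene, with escaping ethylene driving the process. This is an ordinary ring-closing olefin metathesis of a 1,7-diene, a reaction type well established for dienes that carry free tertiary allylic alcohols, allylic silyl ethers, ketones and esters. The one ring formed is the six-membered carbocycle, closed by joining the two inner vinyl carbons as the endocyclic cis C5=C6 bond. No stereocentre is created, since C1 and C4 arrive fixed from steps 2 and 6 and cannot epimerize in the neutral medium (C1 is quaternary, C4 is not alpha to the ketone). The only selectivity needed is cyclization over oligomerization, which is secured by high dilution, the fully substituted C1 and the favourable ring size, while the free C1 hydroxyl, known to accelerate metathesis of an adjacent vinyl group, offsets the crowding at that terminus. The neutral conditions also spare the beta-silyloxy ketone, which base would push toward elimination.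

Step 9
Reactants: 15 [(1R,4R)-4-(tert-butyldimethylsilyloxy)-1-hydroxy-6-oxocyclohex-2-en-1-yl]methyl benzoate
Product: 16 [(1S,2S,5R,6R)-5-(tert-butyldimethylsilyloxy)-2-hydroxy-3-oxo-7-oxabicyclo[4.1.0]heptan-2-yl]methyl benzoate (C5–C6 epoxide cis to O1, trans to O4 and C7)
Conditions: VO(acac)2 (5 mol %), tBuOOH (1.5 equiv, decane), CH2Cl2, 0 °C → rt
Reagents that add atoms: tert-butyl hydroperoxide, CC(C)(C)OO
Why: Hydroxyl-directed vanadium-catalysed epoxidation of a cyclic tertiary allylic alcohol delivers oxygen to C5=C6 from the face of O1, which is also the face left open by the C4 silyloxy and C7 groups on the opposite side, and this fixes the C6–O bond cis to O1.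

Step 10
Reactants: 16 the C5–C6 epoxide; 5 benzoic acid
Product: 17 (1S,2S,3S,6R)-3-[(benzoyloxy)methyl]-6-(tert-butyldimethylsilyloxy)-2,3-dihydroxy-4-oxocyclohexyl benzoate (the O4 silyl ether of the target)
Conditions: PhCO2H (2 equiv), Ti(OiPr)4 (1.5 equiv), CH2Cl2, rt; aq. tartaric acid
Reagents that add atoms: none
Why: Seen from O1 the substrate is a cis-2,3-epoxy alcohol, so in this Caron–Sharpless-type opening titanium bridges O1 and the oxirane oxygen and benzoate attacks the remote carbon C5 anti to its C–O bond (SN2 inversion); attack at C5 is further favoured because C6 is neopentyl-like next to quaternary C1, and the result is C5–OBz trans to C6–OH and cis to O4.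

Step 11
Reactants: 17 the O4 silyl ether of the target
Product: 18 [(1S,2S,3R,4R)-3-(benzoyloxy)-1,2,4-trihydroxy-6-oxocyclohexyl]methyl benzoate (CNP0127041.1)
Conditions: HF·pyridine, THF–pyridine, 0 °C → rt
Reagents that add atoms: none
Why: Acidic fluoride desilylation cleaves the O4–Si bond without generating the alkoxides that would trigger benzoate migration among O4, O5 and O6 or beta-elimination of O4 from the ketone, and it touches no stereocentre.

**Compound list**
1 | (S)-but-3-yn-2-ol | C[C@H](O)C#C | starting material
2 | ethylene | C=C | starting material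
3 | (2S)-3-methylidenepent-4-en-2-ol | C[C@H](O)C(=C)C=C | intermediate
4 | (1S)-1-[(2R)-2-ethenyloxiran-2-yl]ethan-1-ol | C[C@H](O)[C@@]1(C=C)CO1 | intermediate
5 | benzoic acid | OC(=O)c1ccccc1 | starting material
6 | (2R,3S)-2-ethenyl-2,3-dihydroxybutyl benzoate | O=C(OC[C@@](O)([C@H](C)O)C=C)c1ccccc1 | intermediate
7 | (2R)-2-ethenyl-2-hydroxy-3-oxobutyl benzoate | O=C(OC[C@@](O)(C(C)=O)C=C)c1ccccc1 | intermediate
8 | (2R)-2-ethenyl-3-oxo-2-(trimethylsilyloxy)butyl benzoate | O=C(OC[C@@](O[Si](C)(C)C)(C(C)=O)C=C)c1ccccc1 | intermediate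
9 | acrolein | C=CC=O | starting material
10 | enol diisopinocampheylborinate of 8 (boron on the C2 enol oxygen, Ipc groups from (+)-alpha-pinene) | O=C(OC[C@@](O[Si](C)(C)C)(C(=C)OB([C@@H]1C[C@@H]2C[C@H]([C@H]1C)C2(C)C)[C@@H]1C[C@@H]2C[C@H]([C@H]1C)C2(C)C)C=C)c1ccccc1 | intermediate
11 | diisopinocampheylboron aldolate of 12 (boron on O4) | O=C(OC[C@@](O[Si](C)(C)C)(C(=O)C[C@@H](OB([C@@H]1C[C@@H]2C[C@H]([C@H]1C)C2(C)C)[C@@H]1C[C@@H]2C[C@H]([C@H]1C)C2(C)C)C=C)C=C)c1ccccc1 | intermediate
12 | (3R,6R)-3-(benzoyloxymethyl)-6-hydroxy-3-(trimethylsilyloxy)octa-1,7-dien-4-one | O=C(OC[C@@](O[Si](C)(C)C)(C(=O)C[C@@H](O)C=C)C=C)c1ccccc1 | intermediate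
13 | (3R,6R)-3-(benzoyloxymethyl)-6-(tert-butyldimethylsilyloxy)-3-(trimethylsilyloxy)octa-1,7-dien-4-one | O=C(OC[C@@](O[Si](C)(C)C)(C(=O)C[C@@H](O[Si](C)(C)C(C)(C)C)C=C)C=C)c1ccccc1 | intermediate
14 | (3R,6R)-3-(benzoyloxymethyl)-6-(tert-butyldimethylsilyloxy)-3-hydroxyocta-1,7-dien-4-one | O=C(OC[C@@](O)(C(=O)C[C@@H](O[Si](C)(C)C(C)(C)C)C=C)C=C)c1ccccc1 | intermediate
15 | [(1R,4R)-4-(tert-butyldimethylsilyloxy)-1-hydroxy-6-oxocyclohex-2-en-1-yl]methyl benzoate | O=C(OC[C@@]1(O)C(=O)C[C@@H](O[Si](C)(C)C(C)(C)C)C=C1)c1ccccc1 | intermediate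
16 | [(1S,2S,5R,6R)-5-(tert-butyldimethylsilyloxy)-2-hydroxy-3-oxo-7-oxabicyclo[4.1.0]heptan-2-yl]methyl benzoate | O=C(OC[C@@]1(O)C(=O)C[C@@H](O[Si](C)(C)C(C)(C)C)[C@@H]2O[C@H]12)c1ccccc1 | intermediate
17 | (1S,2S,3S,6R)-3-[(benzoyloxy)methyl]-6-(tert-butyldimethylsilyloxy)-2,3-dihydroxy-4-oxocyclohexyl benzoate | O=C(OC[C@@]1(O)C(=O)C[C@@H](O[Si](C)(C)C(C)(C)C)[C@@H](OC(=O)c2ccccc2)[C@@H]1O)c1ccccc1 | intermediate
18 | [(1S,2S,3R,4R)-3-(benzoyloxy)-1,2,4-trihydroxy-6-oxocyclohexyl]methyl benzoate | O=C(OC[C@@]1(O)C(=O)C[C@@H](O)[C@@H](OC(=O)c2ccccc2)[C@@H]1O)c1ccccc1 | target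

Total step count: 11. Longest linear sequence: 11 steps, from 1 to 18.

**Steps most likely to fail**

Step 10. The epoxide is flanked by oxygen-bearing carbons on both sides, so several things may go wrong:
- Attack may leak to C6.
- The C7 benzoate may take part as a neighbouring group at C6.
- The reaction may be slow, because benzoate has to enter on the face that carries the C4 silyloxy group.

The fallback gives up the epoxide and sets out from 15. Dihydroxylation with OsO4 (cat.) and N-methylmorpholine N-oxide in acetone–water should come from the face opposite the C4 silyloxy and C7 groups. It should give the all-cis O1/O5/O6 triol [(1S,2S,3R,4R)-4-(tert-butyldimethylsilyloxy)-1,2,3-trihydroxy-6-oxocyclohexyl]methyl benzoate F1. A Mitsunobu reaction (PPh3, DIAD, PhCO2H, toluene, 0 °C → rt) then activates the C5 hydroxyl. The C6 hydroxyl next to quaternary C1 is too crowded for displacement. Benzoate is introduced at C5 with inversion, and the route is rejoined at 17.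

Step 6. Facial selectivity at the aldehyde may be poor if the reagent control of the Ipc ligands is opposed by the alpha-quaternary centre. The fallback replaces asymmetric induction by a kinetic resolution and sets out from 8.
- An aldol run with an achiral base (LiHMDS, THF, −78 °C, then 9) should give 12 together with its C4 epimer (3R,6S)-3-(benzoyloxymethyl)-6-hydroxy-3-(trimethylsilyloxy)octa-1,7-dien-4-one F2.
- The mixture is treated with Ti(OiPr)4, L-(+)-DIPT and a substoichiometric amount of tBuOOH (4 Å MS, CH2Cl2, −20 °C).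
- The (S)-configured secondary allylic alcohol is the fast-reacting partner of this tartrate. It is converted into the far more polar epoxy alcohol (2R,5S)-2-ethenyl-5-hydroxy-5-[(2R)-oxiran-2-yl]-3-oxo-2-(trimethylsilyloxy)pentyl benzoate F3.
- The (R)-carbinol is left untouched and the silylated C1 vinyl carbinol does not react, so the route is rejoined at 12.

Step 3. C1 of the epoxide is tertiary and allylic. Under Lewis acid it may ionize or suffer SN2′ attack at the vinyl terminus, and the benzoate may then shift to the neighbouring secondary hydroxyl. The fallback changes the oxidation level at which the oxirane is opened and sets out from 4.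
- Parikh–Doering oxidation (SO3·pyridine, DMSO, Et3N, 0 °C) gives the epoxy ketone 1-[(2R)-2-ethenyloxiran-2-yl]ethan-1-one F4.
- In F4 the acyl group disfavours positive charge at C1, and no hydroxyl is left for a Payne rearrangement or acyl shift.
- Purely nucleophilic opening at the CH2 carbon with PhCO2H and catalytic Bu4N(O2CPh) in MeCN at 50 °C rejoins the route at 7.

**Further compounds**
F1 | step 10 | [(1S,2S,3R,4R)-4-(tert-butyldimethylsilyloxy)-1,2,3-trihydroxy-6-oxocyclohexyl]methyl benzoate | O=C(OC[C@@]1(O)C(=O)C[C@@H](O[Si](C)(C)C(C)(C)C)[C@H](O)[C@@H]1O)c1ccccc1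
F2 | step 6 | (3R,6S)-3-(benzoyloxymethyl)-6-hydroxy-3-(trimethylsilyloxy)octa-1,7-dien-4-one | O=C(OC[C@@](O[Si](C)(C)C)(C(=O)C[C@H](O)C=C)C=C)c1ccccc1
F3 | step 6 | (2R,5S)-2-ethenyl-5-hydroxy-5-[(2R)-oxiran-2-yl]-3-oxo-2-(trimethylsilyloxy)pentyl benzoate | O=C(OC[C@@](O[Si](C)(C)C)(C(=O)C[C@H](O)[C@H]1CO1)C=C)c1ccccc1
F4 | step 3 | 1-[(2R)-2-ethenyloxiran-2-yl]ethan-1-one | CC(=O)[C@@]1(C=C)CO1
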